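The target 16 is the achiral flavone 5,7,4'-trihydroxy-6,2',5'-trimethoxyflavone; it has no stereocentre, so no stereochemistry has to be set.
Retrosynthesis: the O7 and O4' benzyl ethers and the 6-O-methyl group come off first, then the pyranone is opened at O1–C8a, then the chain is cut at C2–C3 into 4-O-benzylgallacetophenone and a ring B acid chloride.
Enabling feature: in ring A the oxygens on C5 and C6 are vicinal and O1 on C8a lies para to the C6 oxygen, so ring A is a latent catechol whose ortho-quinone is electrophilic at C8a.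
Forward: ring B is prepared from 2,5-dimethoxybenzaldehyde (steps 1–5) and ring A from gallacetophenone (step 6). C2–C3 is made by C-acylation (step 7), ring C closes by anodic O1–C8a bond formation (step 8), and 6-O-methylation and hydrogenolysis finish the route (steps 9 and 10).

Key step: step 8

Remark: the anode potential given in step 8 is an estimate and is to be fixed from a cyclic voltammogram of 12 in the same medium; flavone numbering is used for the diketone and the quinone as well.

Step 1
Reactants: 1 2,5-dimethoxybenzaldehyde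
Product: 3 2,5-dimethoxyphenol, via aryl formate 2 (not isolated)
Conditions: mCPBA (1.2 equiv), CH2Cl2, 0 °C to rt; then MeOH, HCl (cat.), rt
Reagents that add atoms: 3-chloroperoxybenzoic acid (mCPBA), O=C(OO)c1cccc(Cl)c1
Why: Baeyer–Villiger (Dakin-type) oxidation, in which the electron-rich aryl group with its ortho methoxy substituent migrates in preference to hydride and the aryl formate is then cleaved by acid-catalysed methanolysis.

Step 2
Reactants: 3 2,5-dimethoxyphenol
Product: 4 2-(benzyloxy)-1,4-dimethoxybenzene
Conditions: BnBr (1.1 equiv), K2CO3 (1.5 equiv), DMF, rt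
Reagents that add atoms: benzyl bromide, BrCc1ccccc1
Why: Williamson ether synthesis on the only acidic site, the phenol, with a reactive benzylic halide.

Step 3
Reactants: 4 2-(benzyloxy)-1,4-dimethoxybenzene
Product: 5 1-(benzyloxy)-4-bromo-2,5-dimethoxybenzene
Conditions: NBS (1.05 equiv), MeCN, 0 °C to rt, dark
Reagents that add atoms: N-bromosuccinimide, O=C1CCC(=O)N1Br
Why: Electrophilic aromatic bromination at the position para to the benzyloxy group and ortho to a methoxy group, the most activated and least hindered site, as in the bromination of 1,2,4-trimethoxybenzene.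

Step 4
Reactants: 5 1-(benzyloxy)-4-bromo-2,5-dimethoxybenzene
Product: 7 4-(benzyloxy)-2,5-dimethoxybenzoic acid, via aryllithium 6 (not isolated)
Conditions: n-BuLi (1.1 equiv), THF, −78 °C; CO2 (g), −78 °C to rt; 1 M HCl
Reagents that add atoms: carbon dioxide, O=C=O
Why: Bromine–lithium exchange is fast at −78 °C and should outrun benzylic deprotonation, and the aryllithium is then carboxylated by CO2.

Step 5
Reactants: 7 4-(benzyloxy)-2,5-dimethoxybenzoic acid
Product: 8 4-(benzyloxy)-2,5-dimethoxybenzoyl chloride
Conditions: (COCl)2 (1.5 equiv), DMF (cat.), CH2Cl2, 0 °C to rt; evaporated and used crude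
Reagents that add atoms: oxalyl chloride, O=C(Cl)C(=O)Cl
Why: Acid chloride formation through the catalytic chloroiminium species under conditions that leave the benzyl and methyl ethers untouched.

Step 6
Reactants: 9 gallacetophenone (1-(2,3,4-trihydroxyphenyl)ethanone)
Product: 10 1-[4-(benzyloxy)-2,3-dihydroxyphenyl]ethanone
Conditions: BnBr (1.05 equiv), NaHCO3 (1.2 equiv), DMF, 40 °C, Ar
Reagents that add atoms: benzyl bromide, BrCc1ccccc1
Why: Williamson etherification under weak base, in which only the 4-hydroxyl (para to the acetyl group and the most acidic) is ionised, while the 2-hydroxyl is held in a hydrogen bond to the carbonyl and the 3-hydroxyl is flanked on both sides.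

Step 7
Reactants: 10 1-[4-(benzyloxy)-2,3-dihydroxyphenyl]ethanone; 8 4-(benzyloxy)-2,5-dimethoxybenzoyl chloride
Product: 12 1-[4-(benzyloxy)-2,3-dihydroxyphenyl]-3-[4-(benzyloxy)-2,5-dimethoxyphenyl]propane-1,3-dione, via trilithium polyanion 11 (not isolated)
Conditions: LiN(SiMe3)2 (4.2 equiv), THF, −78 to −10 °C; then 8 (1.0 equiv), THF, −78 °C to rt; cold 1 M HCl to pH 4
Reagents that add atoms: none
Why: Claisen-type C-acylation of the lithium polyanion of a hydroxyacetophenone, in which the enolate carbon is far more nucleophilic than the lithium-bound phenoxides and the fourth equivalent of base stores the diketone as its enolate until the mild acid quench.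

Step 8
Reactants: 12 1-[4-(benzyloxy)-2,3-dihydroxyphenyl]-3-[4-(benzyloxy)-2,5-dimethoxyphenyl]propane-1,3-dione
Product: 14 7-(benzyloxy)-2-[4-(benzyloxy)-2,5-dimethoxyphenyl]-5,6-dihydroxy-4H-chromen-4-one, via ortho-quinone 13 (not isolated)
Conditions: graphite-felt anode, Pt cathode, divided cell, ca. +0.45 V vs Ag/AgCl, stopped at 2.0 F/mol; 12 (5 mM) in MeCN/0.1 M aq. NaH2PO4–Na2HPO4 buffer (pH 7) 1:1, Ar, 20 °C
Reagents that add atoms: none
Why: Proposed new method: the free catechol of ring A gives up two electrons and two protons at the carbon anode to form ortho-quinone 13, in which C8a is the β carbon of both the C5 quinone carbonyl and the C4 ketone; the enol oxygen on C2 adds there and the adduct loses the C8a proton, which restores an aromatic ring A as the 5,6-catechol of 14. The closest known reaction type is the anodic oxidation of catechols in buffered aqueous acetonitrile in the presence of 1,3-dicarbonyl compounds, where the ortho-quinone takes up the dicarbonyl in a Michael addition and the enol oxygen then closes a ring by an intramolecular oxa-Michael step to give benzofurans; here the enol is tethered, so oxygen attack comes first. The pyranone ring closes in a 6-endo-trig mode, O1 adding to the C4a=C8a double bond that lies inside the new ring, whereas attack by C3 would need a four-membered ring and is excluded. No stereocentre is formed. The step needs chemoselective oxidation of ring A, secured by the much lower potential of a free catechol compared with the trialkoxyarene ring B and the benzyl ethers, and regioselective attack at C8a, secured because it is the only quinone carbon within reach of the tethered enol oxygen while C8 is deactivated by the C7 benzyloxy donor. Neutral buffer, high dilution and a charge limited to 2 F/mol are meant to hold back acid-catalysed dehydrative closure through the C5 hydroxyl, intermolecular coupling and over-oxidation of 14, whose quinone should in any case be reduced again by unreacted 12.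

Step 9
Reactants: 14 7-(benzyloxy)-2-[4-(benzyloxy)-2,5-dimethoxyphenyl]-5,6-dihydroxy-4H-chromen-4-one
Product: 15 7-(benzyloxy)-2-[4-(benzyloxy)-2,5-dimethoxyphenyl]-5-hydroxy-6-methoxy-4H-chromen-4-one
Conditions: MeI (1.1 equiv), K2CO3 (1.2 equiv), DMF, rt, Ar
Reagents that add atoms: iodomethane, CI
Why: Williamson methylation under mild base, in which the 6-hydroxyl is the only phenol free to ionise because the 5-hydroxyl is locked in a strong hydrogen bond to the C4 carbonyl, as in the 6-O-methylation of 7-O-benzylated 5,6-dihydroxyflavones.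

Step 10
Reactants: 15 7-(benzyloxy)-2-[4-(benzyloxy)-2,5-dimethoxyphenyl]-5-hydroxy-6-methoxy-4H-chromen-4-one
Product: 16 5,7-dihydroxy-2-(4-hydroxy-2,5-dimethoxyphenyl)-6-methoxy-4H-chromen-4-one
Conditions: H2 (1 atm), 10% Pd/C, THF/MeOH 1:1, rt
Reagents that add atoms: none
Why: Catalytic hydrogenolysis of the two aryl benzyl ethers over Pd/C, under which the aryl methyl ethers and the flavone enone should not be reduced at atmospheric pressure and room temperature.

Compound list
1 | 2,5-dimethoxybenzaldehyde | COc1ccc(OC)c(C=O)c1 | starting material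
2 | 2,5-dimethoxyphenyl formate | COc1ccc(OC)c(OC=O)c1 | intermediate (not isolated)
3 | 2,5-dimethoxyphenol | COc1ccc(OC)c(O)c1 | intermediate
4 | 2-(benzyloxy)-1,4-dimethoxybenzene | COc1ccc(OC)c(OCc2ccccc2)c1 | intermediate
5 | 1-(benzyloxy)-4-bromo-2,5-dimethoxybenzene | COc1cc(OCc2ccccc2)c(OC)cc1Br | intermediate
6 | [4-(benzyloxy)-2,5-dimethoxyphenyl]lithium | [Li]c1cc(OC)c(OCc2ccccc2)cc1OC | intermediate (not isolated)
7 | 4-(benzyloxy)-2,5-dimethoxybenzoic acid | COc1cc(OCc2ccccc2)c(OC)cc1C(=O)O | intermediate
8 | 4-(benzyloxy)-2,5-dimethoxybenzoyl chloride | COc1cc(OCc2ccccc2)c(OC)cc1C(Cl)=O | intermediate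
9 | gallacetophenone (1-(2,3,4-trihydroxyphenyl)ethanone) | CC(=O)c1ccc(O)c(O)c1O | starting material
10 | 1-[4-(benzyloxy)-2,3-dihydroxyphenyl]ethanone | CC(=O)c1ccc(OCc2ccccc2)c(O)c1O | intermediate
11 | trilithium 3-(benzyloxy)-6-(1-oxidoethenyl)benzene-1,2-diolate | [Li+].[Li+].[Li+].C=C([O-])c1ccc(OCc2ccccc2)c([O-])c1[O-] | intermediate (not isolated)
12 | 1-[4-(benzyloxy)-2,3-dihydroxyphenyl]-3-[4-(benzyloxy)-2,5-dimethoxyphenyl]propane-1,3-dione | O=C(CC(=O)c1cc(OC)c(OCc2ccccc2)cc1OC)c1ccc(OCc2ccccc2)c(O)c1O | intermediate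
13 | 1-[4-(benzyloxy)-5,6-dioxocyclohexa-1,3-dien-1-yl]-3-[4-(benzyloxy)-2,5-dimethoxyphenyl]propane-1,3-dione | O=C(CC(=O)c1cc(OC)c(OCc2ccccc2)cc1OC)C1=CC=C(OCc2ccccc2)C(=O)C1=O | intermediate (not isolated)
14 | 7-(benzyloxy)-2-[4-(benzyloxy)-2,5-dimethoxyphenyl]-5,6-dihydroxy-4H-chromen-4-one | COc1cc(-c2cc(=O)c3c(O)c(O)c(OCc4ccccc4)cc3o2)c(OC)cc1OCc1ccccc1 | intermediate
15 | 7-(benzyloxy)-2-[4-(benzyloxy)-2,5-dimethoxyphenyl]-5-hydroxy-6-methoxy-4H-chromen-4-one | COc1cc(-c2cc(=O)c3c(O)c(OC)c(OCc4ccccc4)cc3o2)c(OC)cc1OCc1ccccc1 | intermediate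
16 | 5,7-dihydroxy-2-(4-hydroxy-2,5-dimethoxyphenyl)-6-methoxy-4H-chromen-4-one (CNP0509606.0, no stereocentre) | COc1cc(-c2cc(=O)c3c(O)c(OC)c(O)cc3o2)c(OC)cc1O | target

Total step count: 10
Longest linear sequence: 9 steps (steps 1–5 and 7–10; step 6 is a one-step side branch)

Steps most likely to fail

1. Step 8 (proposed new method). What may go wrong:
- addition of water or buffer to the ortho-quinone before ring closure;
- intermolecular Michael coupling between the diketone carbon of one molecule and the quinone of another;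
- further oxidation of the product catechol;
- dehydrative closure through the C5 hydroxyl, which would give the 7,8-dioxygenated ring system.

The fallback uses known chemistry and closes the pyranone in the classical way through a phenol oxygen already in place at C8a. It sets out from acid chloride 8 and rejoins the route at target 16.
- Commercial 1-(2,4-dihydroxy-6-methoxyphenyl)ethanone would be benzylated at its non-chelated hydroxyl (BnBr, K2CO3, acetone) to 1-[4-(benzyloxy)-2-hydroxy-6-methoxyphenyl]ethanone F1.
- Elbs persulfate oxidation (K2S2O8, aqueous NaOH, 15 °C) would place a sulfate para to the free phenol and give potassium 3-acetyl-6-(benzyloxy)-4-hydroxy-2-methoxyphenyl sulfate F2.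
- Warm dilute HCl would hydrolyse the sulfate to 1-[4-(benzyloxy)-3,6-dihydroxy-2-methoxyphenyl]ethanone F3.
- MeI and K2CO3 in acetone would methylate the non-chelated hydroxyl to 1-[4-(benzyloxy)-6-hydroxy-2,3-dimethoxyphenyl]ethanone F4.
- The lithium dianion of this ketone (LiN(SiMe3)2, THF, −78 °C) would be C-acylated by 8 to 1-[4-(benzyloxy)-6-hydroxy-2,3-dimethoxyphenyl]-3-[4-(benzyloxy)-2,5-dimethoxyphenyl]propane-1,3-dione F5.
- Acid-catalysed cyclodehydration (TsOH cat., toluene, 90 °C) would give 7-(benzyloxy)-2-[4-(benzyloxy)-2,5-dimethoxyphenyl]-5,6-dimethoxy-4H-chromen-4-one F6.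
- BCl3 with pentamethylbenzene (CH2Cl2, −78 to 0 °C) would remove the chelated 5-methyl ether and both benzyl ethers and leave the other three methyl ethers, so that 16 is reached directly.

2. Step 7. What may go wrong: acylation at the phenoxide oxygens in competition with the enolate carbon, or incomplete formation of the polyanion through aggregation. The fallback makes O-acylation the intended first event (Baker–Venkataraman sequence). It sets out from 10 and 8 and returns at 12.
- Ketone 10 would be esterified on both hydroxyls with 8 (2.2 equiv, pyridine, DMAP cat.) to 3-acetyl-6-(benzyloxy)-1,2-phenylene bis[4-(benzyloxy)-2,5-dimethoxybenzoate] F7.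
- KOH in pyridine at 50 °C would transfer the aroyl group of the ester ortho to the ketone onto the enolate carbon and give 6-(benzyloxy)-3-{3-[4-(benzyloxy)-2,5-dimethoxyphenyl]-3-oxopropanoyl}-2-hydroxyphenyl 4-(benzyloxy)-2,5-dimethoxybenzoate F8.
- K2CO3 in MeOH at rt would remove the remaining aryl ester and give 12.

3. Step 6. What may go wrong: alkylation at the 3-hydroxyl or double benzylation in place of clean mono-etherification at O4. The fallback replaces direct alkylation by selective exchange of an acetate. It sets out from 9 and returns at 10.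
- Gallacetophenone 9 would be peracetylated (Ac2O, pyridine) to 4-acetylbenzene-1,2,3-triyl triacetate F9.
- BnBr with K2CO3 and KI in refluxing acetone would exchange only the acetate para to the ketone, the most labile one, for a benzyl ether and give 3-acetyl-6-(benzyloxy)-1,2-phenylene diacetate F10.
- K2CO3 in MeOH at rt would remove the two remaining acetates and give 10.

Further compounds
F1 | step 8 | 1-[4-(benzyloxy)-2-hydroxy-6-methoxyphenyl]ethanone | CC(=O)c1c(O)cc(OCc2ccccc2)cc1OC
F2 | step 8 | potassium 3-acetyl-6-(benzyloxy)-4-hydroxy-2-methoxyphenyl sulfate | CC(=O)c1c(O)cc(OCc2ccccc2)c(OS(=O)(=O)[O-])c1OC.[K+]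
F3 | step 8 | 1-[4-(benzyloxy)-3,6-dihydroxy-2-methoxyphenyl]ethanone | CC(=O)c1c(O)cc(OCc2ccccc2)c(O)c1OC
F4 | step 8 | 1-[4-(benzyloxy)-6-hydroxy-2,3-dimethoxyphenyl]ethanone | CC(=O)c1c(O)cc(OCc2ccccc2)c(OC)c1OC
F5 | step 8 | 1-[4-(benzyloxy)-6-hydroxy-2,3-dimethoxyphenyl]-3-[4-(benzyloxy)-2,5-dimethoxyphenyl]propane-1,3-dione | O=C(CC(=O)c1cc(OC)c(OCc2ccccc2)cc1OC)c1c(O)cc(OCc2ccccc2)c(OC)c1OC
F6 | step 8 | 7-(benzyloxy)-2-[4-(benzyloxy)-2,5-dimethoxyphenyl]-5,6-dimethoxy-4H-chromen-4-one | COc1cc(-c2cc(=O)c3c(OC)c(OC)c(OCc4ccccc4)cc3o2)c(OC)cc1OCc1ccccc1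
F7 | step 7 | 3-acetyl-6-(benzyloxy)-1,2-phenylene bis[4-(benzyloxy)-2,5-dimethoxybenzoate] | CC(=O)c1ccc(OCc2ccccc2)c(OC(=O)c2cc(OC)c(OCc3ccccc3)cc2OC)c1OC(=O)c1cc(OC)c(OCc2ccccc2)cc1OC
F8 | step 7 | 6-(benzyloxy)-3-{3-[4-(benzyloxy)-2,5-dimethoxyphenyl]-3-oxopropanoyl}-2-hydroxyphenyl 4-(benzyloxy)-2,5-dimethoxybenzoate | O=C(CC(=O)c1cc(OC)c(OCc2ccccc2)cc1OC)c1ccc(OCc2ccccc2)c(OC(=O)c2cc(OC)c(OCc3ccccc3)cc2OC)c1O
F9 | step 6 | 4-acetylbenzene-1,2,3-triyl triacetate | CC(=O)Oc1ccc(C(C)=O)c(OC(C)=O)c1OC(C)=O
F10 | step 6 | 3-acetyl-6-(benzyloxy)-1,2-phenylene diacetate | CC(=O)Oc1c(OCc2ccccc2)ccc(C(C)=O)c1OC(C)=O
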